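**Retrosynthetic overview**
1. Last bonds: four O–benzyl groups removed by hydrogenolysis; the N–CH2 bond between the linker and the azecane is made by SN2 of mesylate 27 with (S)-3-methylazecane 41.
2. Pyrrole ring: Hinsberg double Claisen condensation of an N-(3-oxypropyl)iminodiacetate with diethyl oxalate (first C–C bond intermolecular, second ring-closing), then bistriflate, double Suzuki coupling, saponification and double decarboxylation.
3. Quinoline: pyridine ring built on 4-(benzyloxy)-3-methoxyaniline (Meldrum's acid route); the freed 6-OH then directs bromination to C5, giving boronate 15.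
4. Azecane: stereocentre from (R)-Roche ester, chain by Cu-catalysed Grignard–tosylate coupling, ten-membered ring by intramolecular N-alkylation of a 2-nitrobenzenesulfonamide.
5. Ring order: quinoline pyridine ring, then pyrrole, azecane made separately and attached last.

Assumption: the target SMILES carries no axial descriptors, so rotamers about the aryl–pyrrole bonds count as one compound; THP intermediates are racemic at the acetal carbon.

**Fragment A: quinoline boronate**

Step 1
Reactants: 1 2-methoxy-4-nitrophenol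
Product: 2 1-(benzyloxy)-2-methoxy-4-nitrobenzene
Conditions: BnBr, K2CO3, DMF, 60 °C
Reagents that add atoms: benzyl bromide, BrCc1ccccc1
Why: Williamson ether synthesis; the acidic nitrophenol is fully ionised and benzyl bromide is a fast SN2 electrophile.

Step 2
Reactants: 2 1-(benzyloxy)-2-methoxy-4-nitrobenzene
Product: 3 4-(benzyloxy)-3-methoxyaniline
Conditions: Fe powder, NH4Cl, EtOH/H2O, 80 °C
Reagents that add atoms: none
Why: Béchamp-type iron reduction of the nitro group, which leaves the benzyl ether intact (no hydrogenolysis).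

Step 3
Reactants: 3 4-(benzyloxy)-3-methoxyaniline; 4 Meldrum's acid (2,2-dimethyl-1,3-dioxane-4,6-dione); 5 trimethyl orthoformate
Product: 7 5-({[4-(benzyloxy)-3-methoxyphenyl]amino}methylidene)-2,2-dimethyl-1,3-dioxane-4,6-dione, via 5-(methoxymethylidene) Meldrum's acid 6 (not isolated)
Conditions: 4 in HC(OMe)3, reflux, 2 h; then 3, reflux, 2 h
Reagents that add atoms: none
Why: Knoevenagel-type condensation of Meldrum's acid with the orthoformate, then addition–elimination by the aniline nitrogen gives the stable enaminone.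

Step 4
Reactants: 7 5-({[4-(benzyloxy)-3-methoxyphenyl]amino}methylidene)-2,2-dimethyl-1,3-dioxane-4,6-dione
Product: 9 6-(benzyloxy)-7-methoxyquinolin-4(1H)-one, via imidoylketene 8 (not isolated)
Conditions: Ph2O, 250 °C, 15 min
Reagents that add atoms: none
Why: Gould–Jacobs-type thermolysis (loss of acetone and CO2) gives an imidoylketene that closes by electrocyclisation at the unhindered ring position para to OMe, fixing the 6,7-pattern.

Step 5
Reactants: 9 6-(benzyloxy)-7-methoxyquinolin-4(1H)-one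
Product: 10 6-(benzyloxy)-4-chloro-7-methoxyquinoline
Conditions: POCl3, 100 °C
Reagents that add atoms: phosphoryl chloride, O=P(Cl)(Cl)Cl
Why: deoxychlorination of the 4-quinolone by O-phosphorylation and addition–elimination of chloride.

Step 6
Reactants: 10 6-(benzyloxy)-4-chloro-7-methoxyquinoline
Product: 11 7-methoxyquinolin-6-ol
Conditions: H2 (1 atm), 10% Pd/C, NaOAc, MeOH, rt
Reagents that add atoms: none
Why: catalytic hydrogenolysis removes both the activated 4-chloride and the O-benzyl group, freeing only the 6-OH.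

Step 7
Reactants: 11 7-methoxyquinolin-6-ol
Product: 12 5-bromo-7-methoxyquinolin-6-ol
Conditions: NBS (1.0 equiv), MeCN, 0 °C
Reagents that add atoms: N-bromosuccinimide, O=C1CCC(=O)N1Br
Why: electrophilic aromatic bromination; the free phenol outcompetes the methyl ether and directs to its ortho alpha position C5, as in 2-naphthol.

Step 8
Reactants: 12 5-bromo-7-methoxyquinolin-6-ol
Product: 13 5-bromoquinoline-6,7-diol
Conditions: BBr3, CH2Cl2, −78 °C → rt; then MeOH; pH 7 work-up
Reagents that add atoms: none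
Why: Lewis-acid cleavage of the aryl methyl ether at a robust, simple stage.

Step 9
Reactants: 13 5-bromoquinoline-6,7-diol
Product: 14 6,7-bis(benzyloxy)-5-bromoquinoline
Conditions: BnBr (2.2 equiv), K2CO3, DMF, 50 °C
Reagents that add atoms: benzyl bromide, BrCc1ccccc1
Why: double Williamson etherification; the phenoxides react much faster than the quinoline nitrogen.

Step 10
Reactants: 14 6,7-bis(benzyloxy)-5-bromoquinoline
Product: 15 6,7-bis(benzyloxy)-5-(4,4,5,5-tetramethyl-1,3,2-dioxaborolan-2-yl)quinoline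
Conditions: B2pin2, Pd(OAc)2 (2 mol%), SPhos (4 mol%), KOAc, 1,4-dioxane, 100 °C
Reagents that add atoms: bis(pinacolato)diboron, CC1(C)OB(OC1(C)C)B1OC(C)(C)C(C)(C)O1
Why: Miyaura borylation (oxidative addition to zerovalent palladium, acetate-assisted transmetalation, reductive elimination); the bulky ligand tolerates the two ortho substituents.

**Fragment B: pyrrole core**

Step 11
Reactants: 16 diethyl iminodiacetate; 17 2-(3-bromopropoxy)tetrahydro-2H-pyran
Product: 18 diethyl 2,2'-{[3-(tetrahydro-2H-pyran-2-yloxy)propyl]azanediyl}diacetate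
Conditions: K2CO3, KI (cat.), MeCN, reflux
Reagents that add atoms: none
Why: SN2 N-alkylation of the secondary amine by a primary bromide with in-situ Finkelstein catalysis.

Step 12
Reactants: 18 diethyl 2,2'-{[3-(tetrahydro-2H-pyran-2-yloxy)propyl]azanediyl}diacetate; 19 diethyl oxalate
Product: 21 diethyl 3,4-dihydroxy-1-[3-(tetrahydro-2H-pyran-2-yloxy)propyl]-1H-pyrrole-2,5-dicarboxylate, via acyclic oxalyl Claisen adduct 20 (not isolated)
Conditions: NaOEt (3 equiv), EtOH, reflux; then AcOH/H2O, 0 °C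
Reagents that add atoms: none
Why: Hinsberg pyrrole synthesis; an intermolecular Claisen condensation of the glycinate enolate with diethyl oxalate forms the first C–C bond (20), and a ring-closing second Claisen condensation plus enolisation to the aromatic dihydroxypyrrole dianion drives the sequence.

Step 13
Reactants: 21 diethyl 3,4-dihydroxy-1-[3-(tetrahydro-2H-pyran-2-yloxy)propyl]-1H-pyrrole-2,5-dicarboxylate
Product: 22 diethyl 1-[3-(tetrahydro-2H-pyran-2-yloxy)propyl]-3,4-bis{[(trifluoromethyl)sulfonyl]oxy}-1H-pyrrole-2,5-dicarboxylate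
Conditions: Tf2O (2.5 equiv), pyridine, CH2Cl2, 0 °C
Reagents that add atoms: trifluoromethanesulfonic anhydride, O=S(=O)(OS(=O)(=O)C(F)(F)F)C(F)(F)F
Why: O-sulfonylation of the two acidic enolic hydroxyls; pyridine buffers the acid so the THP acetal survives.

Step 14
Reactants: 22 pyrrole bistriflate; 15 6,7-bis(benzyloxy)-5-(4,4,5,5-tetramethyl-1,3,2-dioxaborolan-2-yl)quinoline (2.8 equiv)
Product: 23 diethyl 3,4-bis[6,7-bis(benzyloxy)quinolin-5-yl]-1-[3-(tetrahydro-2H-pyran-2-yloxy)propyl]-1H-pyrrole-2,5-dicarboxylate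
Conditions: Pd(OAc)2 (5 mol%), SPhos (10 mol%), K3PO4, toluene/H2O 10:1, 100 °C
Reagents that add atoms: none
Why: double Suzuki–Miyaura coupling; the ester-activated triflates add readily to zerovalent palladium and the dialkylbiarylphosphine ligand is suited to hindered biaryl bonds.

Step 15
Reactants: 23 diaryl pyrrole diester
Product: 24 3,4-bis[6,7-bis(benzyloxy)quinolin-5-yl]-1-[3-(tetrahydro-2H-pyran-2-yloxy)propyl]-1H-pyrrole-2,5-dicarboxylic acid
Conditions: KOH, EtOH/H2O 1:1, reflux; then AcOH to pH 5, 0 °C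
Reagents that add atoms: potassium hydroxide, [K+].[OH-]
Why: saponification of the two esters; benzyl ethers and the THP acetal are stable to hot base.

Step 16
Reactants: 24 pyrrole-2,5-dicarboxylic acid
Product: 25 5,5'-{1-[3-(tetrahydro-2H-pyran-2-yloxy)propyl]-1H-pyrrole-3,4-diyl}bis[6,7-bis(benzyloxy)quinoline]
Conditions: Cu2O (0.2 equiv), quinoline, 200 °C, 30 min, Ar
Reagents that add atoms: none
Why: copper-mediated thermal protodecarboxylation of pyrrole alpha-carboxylic acids; any THP loss at this temperature is harmless because step 17 removes that group.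

Step 17
Reactants: 25 THP ether
Product: 26 3-{3,4-bis[6,7-bis(benzyloxy)quinolin-5-yl]-1H-pyrrol-1-yl}propan-1-ol
Conditions: PPTS (0.5 equiv), MeOH, 50 °C
Reagents that add atoms: none
Why: mild acid-catalysed transacetalisation to methanol frees the primary alcohol without harming the pyrrole or benzyl ethers.

Step 18
Reactants: 26 primary alcohol
Product: 27 3-{3,4-bis[6,7-bis(benzyloxy)quinolin-5-yl]-1H-pyrrol-1-yl}propyl methanesulfonate
Conditions: MsCl, Et3N, CH2Cl2, 0 °C
Reagents that add atoms: methanesulfonyl chloride, CS(=O)(=O)Cl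
Why: sulfonylation of the primary alcohol via the sulfene pathway gives the leaving group for amination; used directly.

**Fragment C: (S)-3-methylazecane**

Step 19
Reactants: 28 methyl (R)-3-hydroxy-2-methylpropanoate (Roche ester)
Product: 29 methyl (R)-3-[(tert-butyldimethylsilyl)oxy]-2-methylpropanoate
Conditions: TBSCl, imidazole, CH2Cl2, rt
Reagents that add atoms: tert-butyldimethylsilyl chloride, CC(C)(C)[Si](C)(C)Cl
Why: silylation of the primary alcohol under weakly basic conditions; the stereocentre comes from the chiral pool and is untouched.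

Step 20
Reactants: 29 silyl-protected Roche ester
Product: 30 (S)-3-[(tert-butyldimethylsilyl)oxy]-2-methylpropan-1-ol
Conditions: i-Bu2AlH (2.5 equiv), CH2Cl2, −78 → 0 °C; aq. KNaC4H4O6 (potassium sodium tartrate)
Reagents that add atoms: none
Why: hydride reduction of the ester to the primary alcohol at low temperature without strong base, so no 1,3-silyl shift (which would racemise) occurs; the descriptor changes only through CIP priorities.

Step 21
Reactants: 30 (S)-3-[(tert-butyldimethylsilyl)oxy]-2-methylpropan-1-ol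
Product: 31 (R)-3-[(tert-butyldimethylsilyl)oxy]-2-methylpropyl 4-methylbenzenesulfonate
Conditions: TsCl, Et3N, DMAP (cat.), CH2Cl2, 0 °C → rt
Reagents that add atoms: 4-methylbenzenesulfonyl chloride, Cc1ccc(cc1)S(=O)(=O)Cl
Why: tosylation of the primary alcohol under amine base, again avoiding alkoxide formation.

Step 22
Reactants: 31 (R)-tosylate; 32 1-bromo-6-chlorohexane
Product: 34 tert-butyl{[(S)-9-chloro-2-methylnonyl]oxy}dimethylsilane, via (6-chlorohexyl)magnesium bromide 33 (not isolated)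
Conditions: 32, Mg, THF, 40 °C; then 31, Li2CuCl4 (5 mol%), THF, −20 °C → rt
Reagents that add atoms: none
Why: Kochi-type copper-catalysed sp3–sp3 coupling of a Grignard reagent with a primary tosylate; magnesium inserts only into the C–Br bond, the alkyl chloride is inert, and the stereocentre is not involved.

Step 23
Reactants: 34 silyl ether
Product: 35 (S)-9-chloro-2-methylnonan-1-ol
Conditions: TsOH·H2O (0.1 equiv), MeOH, rt
Reagents that add atoms: none
Why: acid-catalysed methanolysis of the primary silyl ether.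

Step 24
Reactants: 35 (S)-9-chloro-2-methylnonan-1-ol; 36 tert-butyl [(2-nitrophenyl)sulfonyl]carbamate
Product: 37 tert-butyl [(S)-9-chloro-2-methylnonyl][(2-nitrophenyl)sulfonyl]carbamate
Conditions: PPh3, DIAD, THF, 0 °C → rt
Reagents that add atoms: none
Why: Fukuyama–Mitsunobu N-alkylation of the acidic sulfonyl carbamate at the primary carbinol; the adjacent stereocentre is not touched and the chloride is a spectator.

Step 25
Reactants: 37 N-Boc sulfonamide
Product: 38 N-[(S)-9-chloro-2-methylnonyl]-2-nitrobenzenesulfonamide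
Conditions: TFA, CH2Cl2, rt
Reagents that add atoms: none
Why: acidolytic Boc cleavage (loss of isobutene and CO2) leaves the acidic N–H sulfonamide.

Step 26
Reactants: 38 chloro sulfonamide
Product: 39 N-[(S)-9-iodo-2-methylnonyl]-2-nitrobenzenesulfonamide
Conditions: NaI (5 equiv), acetone, reflux
Reagents that add atoms: sodium iodide, [Na+].[I-]
Why: Finkelstein halide exchange driven by precipitation of NaCl gives the better leaving group for ring closure.

Step 27
Reactants: 39 iodo sulfonamide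
Product: 40 (S)-3-methyl-1-[(2-nitrophenyl)sulfonyl]azecane
Conditions: Cs2CO3 (3 equiv), MeCN, 65 °C, slow addition of 39 to 0.005 M final concentration
Reagents that add atoms: none
Why: Fukuyama-type intramolecular SN2 N-alkylation of the sulfonamide anion at an unbranched primary iodide under high dilution, a method that works for 8- to 10-membered cyclic amines.

Step 28
Reactants: 40 (S)-3-methyl-1-[(2-nitrophenyl)sulfonyl]azecane
Product: 41 (S)-3-methylazecane
Conditions: PhSH, K2CO3, DMF, rt; acid–base extraction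
Reagents that add atoms: none
Why: Fukuyama deprotection; thiolate adds ipso to the nitroarene (Meisenheimer complex) and the sulfonamide collapses with loss of SO2 to the free secondary amine.

**Assembly**

Step 29
Reactants: 27 mesylate; 41 (S)-3-methylazecane (1.3 equiv)
Product: 42 (S)-1-(3-{3,4-bis[6,7-bis(benzyloxy)quinolin-5-yl]-1H-pyrrol-1-yl}propyl)-3-methylazecane
Conditions: K2CO3, NaI (0.2 equiv), MeCN, 70 °C
Reagents that add atoms: none
Why: SN2 amination of a primary mesylate by the secondary amine, which is far more nucleophilic than the quinoline nitrogens; the stereocentre is remote.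

Step 30
Reactants: 42 tetrabenzyl ether
Product: 43 5,5'-(1-{3-[(S)-3-methylazecan-1-yl]propyl}-1H-pyrrole-3,4-diyl)bis(quinoline-6,7-diol)
Conditions: H2 (1 atm), 10% Pd/C, degassed MeOH/THF, rt; filtered and handled under Ar
Reagents that add atoms: none
Why: hydrogenolysis of the four aryl benzyl ethers under neutral conditions frees the air-sensitive bis-catechol without acid or Lewis acid and leaves the stereocentre unchanged.

**Compound list**
1 | 2-methoxy-4-nitrophenol | COc1cc(ccc1O)[N+](=O)[O-] | starting material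
2 | 1-(benzyloxy)-2-methoxy-4-nitrobenzene | COc1cc(ccc1OCc1ccccc1)[N+](=O)[O-] | intermediate
3 | 4-(benzyloxy)-3-methoxyaniline | COc1cc(N)ccc1OCc1ccccc1 | intermediate
4 | Meldrum's acid | CC1(C)OC(=O)CC(=O)O1 | starting material
5 | trimethyl orthoformate | COC(OC)OC | starting material
6 | 5-(methoxymethylidene)-2,2-dimethyl-1,3-dioxane-4,6-dione | COC=C1C(=O)OC(C)(C)OC1=O | intermediate
7 | 5-({[4-(benzyloxy)-3-methoxyphenyl]amino}methylidene)-2,2-dimethyl-1,3-dioxane-4,6-dione | COc1cc(NC=C2C(=O)OC(C)(C)OC2=O)ccc1OCc1ccccc1 | intermediate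
8 | 3-{[4-(benzyloxy)-3-methoxyphenyl]imino}prop-1-en-1-one (imidoylketene) | COc1cc(N=CC=C=O)ccc1OCc1ccccc1 | intermediate
9 | 6-(benzyloxy)-7-methoxyquinolin-4(1H)-one | COc1cc2[nH]ccc(=O)c2cc1OCc1ccccc1 | intermediate
10 | 6-(benzyloxy)-4-chloro-7-methoxyquinoline | COc1cc2nccc(Cl)c2cc1OCc1ccccc1 | intermediate
11 | 7-methoxyquinolin-6-ol | COc1cc2ncccc2cc1O | intermediate
12 | 5-bromo-7-methoxyquinolin-6-ol | COc1cc2ncccc2c(Br)c1O | intermediate
13 | 5-bromoquinoline-6,7-diol | Oc1cc2ncccc2c(Br)c1O | intermediate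
14 | 6,7-bis(benzyloxy)-5-bromoquinoline | Brc1c(OCc2ccccc2)c(OCc2ccccc2)cc2ncccc12 | intermediate
15 | 6,7-bis(benzyloxy)-5-(4,4,5,5-tetramethyl-1,3,2-dioxaborolan-2-yl)quinoline | CC1(C)OB(OC1(C)C)c1c(OCc2ccccc2)c(OCc2ccccc2)cc2ncccc12 | intermediate
16 | diethyl iminodiacetate | CCOC(=O)CNCC(=O)OCC | starting material
17 | 2-(3-bromopropoxy)tetrahydro-2H-pyran (racemic) | BrCCCOC1CCCCO1 | starting material
18 | diethyl 2,2'-{[3-(tetrahydro-2H-pyran-2-yloxy)propyl]azanediyl}diacetate | CCOC(=O)CN(CCCOC1CCCCO1)CC(=O)OCC | intermediate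
19 | diethyl oxalate | CCOC(=O)C(=O)OCC | starting material
20 | diethyl 2-{(2-ethoxy-2-oxoethyl)[3-(tetrahydro-2H-pyran-2-yloxy)propyl]amino}-3-oxobutanedioate | CCOC(=O)CN(CCCOC1CCCCO1)C(C(=O)OCC)C(=O)C(=O)OCC | intermediate
21 | diethyl 3,4-dihydroxy-1-[3-(tetrahydro-2H-pyran-2-yloxy)propyl]-1H-pyrrole-2,5-dicarboxylate | CCOC(=O)c1c(O)c(O)c(C(=O)OCC)n1CCCOC1CCCCO1 | intermediate
22 | diethyl 1-[3-(tetrahydro-2H-pyran-2-yloxy)propyl]-3,4-bis{[(trifluoromethyl)sulfonyl]oxy}-1H-pyrrole-2,5-dicarboxylate | CCOC(=O)c1c(OS(=O)(=O)C(F)(F)F)c(OS(=O)(=O)C(F)(F)F)c(C(=O)OCC)n1CCCOC1CCCCO1 | intermediate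
23 | diethyl 3,4-bis[6,7-bis(benzyloxy)quinolin-5-yl]-1-[3-(tetrahydro-2H-pyran-2-yloxy)propyl]-1H-pyrrole-2,5-dicarboxylate | CCOC(=O)c1c(-c2c(OCc3ccccc3)c(OCc3ccccc3)cc3ncccc23)c(-c2c(OCc3ccccc3)c(OCc3ccccc3)cc3ncccc23)c(C(=O)OCC)n1CCCOC1CCCCO1 | intermediate
24 | 3,4-bis[6,7-bis(benzyloxy)quinolin-5-yl]-1-[3-(tetrahydro-2H-pyran-2-yloxy)propyl]-1H-pyrrole-2,5-dicarboxylic acid | OC(=O)c1c(-c2c(OCc3ccccc3)c(OCc3ccccc3)cc3ncccc23)c(-c2c(OCc3ccccc3)c(OCc3ccccc3)cc3ncccc23)c(C(=O)O)n1CCCOC1CCCCO1 | intermediate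
25 | 5,5'-{1-[3-(tetrahydro-2H-pyran-2-yloxy)propyl]-1H-pyrrole-3,4-diyl}bis[6,7-bis(benzyloxy)quinoline] | O(CCCn1cc(-c2c(OCc3ccccc3)c(OCc3ccccc3)cc3ncccc23)c(-c2c(OCc3ccccc3)c(OCc3ccccc3)cc3ncccc23)c1)C1CCCCO1 | intermediate
26 | 3-{3,4-bis[6,7-bis(benzyloxy)quinolin-5-yl]-1H-pyrrol-1-yl}propan-1-ol | OCCCn1cc(-c2c(OCc3ccccc3)c(OCc3ccccc3)cc3ncccc23)c(-c2c(OCc3ccccc3)c(OCc3ccccc3)cc3ncccc23)c1 | intermediate
27 | 3-{3,4-bis[6,7-bis(benzyloxy)quinolin-5-yl]-1H-pyrrol-1-yl}propyl methanesulfonate | CS(=O)(=O)OCCCn1cc(-c2c(OCc3ccccc3)c(OCc3ccccc3)cc3ncccc23)c(-c2c(OCc3ccccc3)c(OCc3ccccc3)cc3ncccc23)c1 | intermediate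
28 | methyl (R)-3-hydroxy-2-methylpropanoate | C[C@H](CO)C(=O)OC | starting material
29 | methyl (R)-3-[(tert-butyldimethylsilyl)oxy]-2-methylpropanoate | C[C@H](CO[Si](C)(C)C(C)(C)C)C(=O)OC | intermediate
30 | (S)-3-[(tert-butyldimethylsilyl)oxy]-2-methylpropan-1-ol | C[C@H](CO[Si](C)(C)C(C)(C)C)CO | intermediate
31 | (R)-3-[(tert-butyldimethylsilyl)oxy]-2-methylpropyl 4-methylbenzenesulfonate | C[C@H](CO[Si](C)(C)C(C)(C)C)COS(=O)(=O)c1ccc(C)cc1 | intermediate
32 | 1-bromo-6-chlorohexane | ClCCCCCCBr | starting material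
33 | (6-chlorohexyl)magnesium bromide | ClCCCCCC[Mg]Br | intermediate
34 | tert-butyl{[(S)-9-chloro-2-methylnonyl]oxy}dimethylsilane | C[C@H](CO[Si](C)(C)C(C)(C)C)CCCCCCCCl | intermediate
35 | (S)-9-chloro-2-methylnonan-1-ol | C[C@H](CO)CCCCCCCCl | intermediate
36 | tert-butyl [(2-nitrophenyl)sulfonyl]carbamate | CC(C)(C)OC(=O)NS(=O)(=O)c1ccccc1[N+](=O)[O-] | starting material
37 | tert-butyl [(S)-9-chloro-2-methylnonyl][(2-nitrophenyl)sulfonyl]carbamate | C[C@H](CN(C(=O)OC(C)(C)C)S(=O)(=O)c1ccccc1[N+](=O)[O-])CCCCCCCCl | intermediate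
38 | N-[(S)-9-chloro-2-methylnonyl]-2-nitrobenzenesulfonamide | C[C@H](CNS(=O)(=O)c1ccccc1[N+](=O)[O-])CCCCCCCCl | intermediate
39 | N-[(S)-9-iodo-2-methylnonyl]-2-nitrobenzenesulfonamide | C[C@H](CNS(=O)(=O)c1ccccc1[N+](=O)[O-])CCCCCCCI | intermediate
40 | (S)-3-methyl-1-[(2-nitrophenyl)sulfonyl]azecane | C[C@H]1CCCCCCCN(C1)S(=O)(=O)c1ccccc1[N+](=O)[O-] | intermediate
41 | (S)-3-methylazecane | C[C@H]1CCCCCCCNC1 | intermediate
42 | (S)-1-(3-{3,4-bis[6,7-bis(benzyloxy)quinolin-5-yl]-1H-pyrrol-1-yl}propyl)-3-methylazecane | C[C@H]1CCCCCCCN(CCCn2cc(-c3c(OCc4ccccc4)c(OCc4ccccc4)cc4ncccc34)c(-c3c(OCc4ccccc4)c(OCc4ccccc4)cc4ncccc34)c2)C1 | intermediate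
43 | 5,5'-(1-{3-[(S)-3-methylazecan-1-yl]propyl}-1H-pyrrole-3,4-diyl)bis(quinoline-6,7-diol) | C[C@H]1CCCCCCCN(CCCn2cc(-c3c(O)c(O)cc4ncccc34)c(-c3c(O)c(O)cc4ncccc34)c2)C1 | target

**Totals**
Total step count: 30.
Longest linear sequence: 17 steps (steps 1–10, 14–18, 29, 30).

**Three steps most likely to fail**

Step 14 (double Suzuki coupling of a di-ortho-substituted boronate onto adjacent, ester-flanked triflates). The fallback sets out from bromide 14 and comes back at diester 23. Bromine–lithium exchange on 14 (n-BuLi, THF, −78 °C) gives [6,7-bis(benzyloxy)quinolin-5-yl]lithium F1. Acylation of two equivalents of it with 1,4-dimethylpiperazine-2,3-dione gives the benzil 1,2-bis[6,7-bis(benzyloxy)quinolin-5-yl]ethane-1,2-dione F2. A Hinsberg double aldol condensation–dehydration of F2 with iminodiacetate 18 (NaOEt, EtOH, reflux) then builds the pyrrole with both aryl groups already in place and delivers 23.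

Step 16 (thermal double decarboxylation at 200 °C). The fallback sets out from diacid 24 and comes back at 25. Iododecarboxylation (I2, KI, NaHCO3, CH2Cl2/H2O, rt) gives 5,5'-{2,5-diiodo-1-[3-(tetrahydro-2H-pyran-2-yloxy)propyl]-1H-pyrrole-3,4-diyl}bis[6,7-bis(benzyloxy)quinoline] F3. Homogeneous hydrodeiodination (Pd(PPh3)4 cat., HCO2H, Et3N, DMF, 60 °C) leaves the benzyl ethers intact and gives 25.

Step 27 (ten-membered ring closure). The fallback sets out from chloro alcohol 35 and comes back at 40, closing the other C–N bond by a different reaction. N-alkylation of carbamate 36 with the chloride end of 35 (K2CO3, NaI, DMF, 70 °C) gives tert-butyl [(S)-9-hydroxy-8-methylnonyl][(2-nitrophenyl)sulfonyl]carbamate F4. TFA removes the Boc group to give N-[(S)-9-hydroxy-8-methylnonyl]-2-nitrobenzenesulfonamide F5. An intramolecular Fukuyama–Mitsunobu reaction (PPh3, DEAD, toluene, slow addition to 0.005 M) closes the ring at the carbinol carbon to give 40 with the stereocentre untouched.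

**Further compounds**
F1 | step 14 | [6,7-bis(benzyloxy)quinolin-5-yl]lithium | [Li]c1c(OCc2ccccc2)c(OCc2ccccc2)cc2ncccc12
F2 | step 14 | 1,2-bis[6,7-bis(benzyloxy)quinolin-5-yl]ethane-1,2-dione | O=C(C(=O)c1c(OCc2ccccc2)c(OCc2ccccc2)cc2ncccc12)c1c(OCc2ccccc2)c(OCc2ccccc2)cc2ncccc12
F3 | step 16 | 5,5'-{2,5-diiodo-1-[3-(tetrahydro-2H-pyran-2-yloxy)propyl]-1H-pyrrole-3,4-diyl}bis[6,7-bis(benzyloxy)quinoline] | Ic1c(-c2c(OCc3ccccc3)c(OCc3ccccc3)cc3ncccc23)c(-c2c(OCc3ccccc3)c(OCc3ccccc3)cc3ncccc23)c(I)n1CCCOC1CCCCO1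
F4 | step 27 | tert-butyl [(S)-9-hydroxy-8-methylnonyl][(2-nitrophenyl)sulfonyl]carbamate | C[C@H](CO)CCCCCCCN(C(=O)OC(C)(C)C)S(=O)(=O)c1ccccc1[N+](=O)[O-]
F5 | step 27 | N-[(S)-9-hydroxy-8-methylnonyl]-2-nitrobenzenesulfonamide | C[C@H](CO)CCCCCCCNS(=O)(=O)c1ccccc1[N+](=O)[O-]
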